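**Plan**

1. Retrosynthesis: the ester C–O bond is cut first, giving 19-(furan-2-yl)nonadeca-5,7-diynoic acid and 11-(furan-2-yl)undeca-4,6-diyn-1-ol. Each diyne is then cut at its central sp–sp bond (C6–C7 of the acid, C5–C6 of the alcohol), and each furyl-alkyl alkyne at its CH2–C(sp) bond (C8–C9 of the acid, C7–C8 of the alcohol).
2. Enabling feature: the acid-side furan (O1, C2, C3, C4, C5) carries its only substituent, the undecyl chain C9–C19, on C2. Its C3=C4 bond therefore joins two unsubstituted CH carbons and can be cut to two vinyl groups on a mixed acetal, with C5 as the acetal carbon and C2 as the carbinol carbon.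
3. Forward, acid half: 12-bromododecanal and vinylmagnesium bromide give the allylic alcohol, methoxyallene gives the mixed acetal, and metathesis with aromatisation closes the furan, the only ring made in the route. Acetylide displacement and Cadiot–Chodkiewicz coupling with 6-bromohex-5-ynoic acid complete the diynoic acid.
4. Forward, alcohol half: purchased furan is lithiated and alkylated with 1,4-dibromobutane, extended with acetylide and coupled with 5-bromopent-4-yn-1-ol. A Steglich esterification joins the two halves last.
5. Stereochemistry: the target has no stereocentre and no stereogenic double bond. The carbinol and acetal centres of the metathesis precursor are carried as mixtures and vanish on aromatisation.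

Key step: step 4

Remark on the chemistry: the long-chain furan is built by metathesis from the commercial ω-bromo alcohol, whereas the short-chain furan is taken from furan itself, because a one-step C2 alkylation with cheap 1,4-dibromobutane in excess is sufficient there.

**Step 1**
Reactants: 1 12-bromododecan-1-ol
Product: 2 12-bromododecanal
Conditions: TEMPO (10 mol%), PhI(OAc)2 (1.1 equiv), CH2Cl2, rt
Reagents that add atoms: none
Why: The TEMPO/PhI(OAc)2 oxidation of a primary alcohol should stop cleanly at the aldehyde and leaves the primary bromide untouched.

**Step 2**
Reactants: 2 12-bromododecanal; 3 vinylmagnesium bromide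
Product: 4 14-bromotetradec-1-en-3-ol (racemic)
Conditions: THF, −78 °C → 0 °C; then sat. aq NH4Cl
Reagents that add atoms: none
Why: Grignard 1,2-addition to an unhindered aldehyde at low temperature is far faster than any attack on the remote primary bromide, and the racemic carbinol centre is of no consequence because it becomes the sp2 carbon C2 of the furan.

**Step 3**
Reactants: 4 14-bromotetradec-1-en-3-ol; 5 methoxyallene
Product: 6 14-bromo-3-[(1-methoxyprop-2-en-1-yl)oxy]tetradec-1-ene (mixture of diastereomers)
Conditions: Pd(OAc)2 (5 mol%), Ph2P(CH2)3PPh2 (7.5 mol%), Et3N (1.5 equiv), MeCN, rt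
Reagents that add atoms: none
Why: In this palladium-catalysed hydroalkoxylation of an alkoxyallene, a palladium hydride generated from zerovalent palladium and the alcohol adds to the allene to give an alkoxy-substituted π-allyl complex that the alkoxide attacks at the oxygen-bearing terminus, which under basic conditions should deliver the acid-labile mixed acetal with an unselective acetal centre that is destroyed later.

**Step 4**
Reactants: 6 14-bromo-3-[(1-methoxyprop-2-en-1-yl)oxy]tetradec-1-ene
Product: 8 2-(11-bromoundecyl)furan, via methoxydihydrofuran 7 (not isolated)
Conditions: second-generation Grubbs catalyst (H2IMes)(PCy3)Cl2Ru=CHPh (3 mol%), CH2Cl2 (0.01 M), 40 °C; then CF3CO2H (10 mol%), rt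
Reagents that add atoms: none
Why: The ruthenium benzylidene exchanges onto one terminal vinyl group, and the resulting alkylidene undergoes [2+2] cycloaddition and cycloreversion with the second vinyl group across the acetal oxygen, releasing ethene and leaving the C3=C4 bond in the 2,5-dihydrofuran 7. Trifluoroacetic acid then ionises the acetal carbon C5 with loss of methanol to a cyclic oxocarbenium ion, and loss of the C2 proton gives the aromatic furan. The closest known reaction type is ring-closing olefin metathesis of allylic mixed acetals followed by acid-promoted elimination of the alcohol to furans. The single ring is closed as a five-membered ring by ring-closing metathesis of a 1,6-diene whose tether contains the ring oxygen. No stereocentre is created, since both centres of 6 become sp2 carbons. The step needs ring closure to outrun intermolecular metathesis and the chain to sit on C2 only: the first is secured by the unstrained five-membered ring, two monosubstituted terminal alkenes and high dilution, the second by the carbinol carbon being the only chain-bearing ring atom, while the absence of any alkyne excludes enyne metathesis and the primary bromide is inert to the carbene.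

**Step 5**
Reactants: 8 2-(11-bromoundecyl)furan
Product: 9 2-(tridec-12-yn-1-yl)furan
Conditions: LiC≡CH·H2NCH2CH2NH2 (1.5 equiv), DMSO, 10 °C → rt
Reagents that add atoms: lithium acetylide–ethylenediamine complex, [Li]C#C.NCCN
Why: SN2 alkylation of lithium acetylide by a primary bromide in DMSO should be clean because the furan C–H bonds are much less acidic than acetylene and no base-sensitive group is present.

**Step 6**
Reactants: 10 hex-5-ynoic acid
Product: 11 6-bromohex-5-ynoic acid
Conditions: Br2 (1.1 equiv), aq KOH (excess), 0 °C; then cold HCl to pH 2
Reagents that add atoms: bromine, BrBr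
Why: In this hypobromite bromination of a terminal alkyne, the acetylide present at equilibrium attacks the electrophilic bromine of potassium hypobromite made in the flask, while the acid is carried through as its potassium carboxylate.

**Step 7**
Reactants: 9 2-(tridec-12-yn-1-yl)furan; 11 6-bromohex-5-ynoic acid
Product: 12 19-(furan-2-yl)nonadeca-5,7-diynoic acid
Conditions: CuCl (10 mol%), NH2OH·HCl, n-BuNH2 (30% aq)/MeOH/THF, 0 °C → rt; then cold 1 M HCl to pH 3
Reagents that add atoms: none
Why: In the Cadiot–Chodkiewicz coupling the copper acetylide of 9 should couple with the bromoalkyne to give the unsymmetrical 1,3-diyne, with hydroxylamine keeping copper monovalent to suppress oxidative homocoupling and the acid tolerated as its ammonium carboxylate.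

**Step 8**
Reactants: 13 furan; 14 1,4-dibromobutane
Product: 16 2-(4-bromobutyl)furan, via 2-furyllithium 15 (not isolated)
Conditions: n-BuLi (1.0 equiv), THF, −78 → 0 °C; then Br(CH2)4Br (3 equiv), −78 °C → rt
Reagents that add atoms: none
Why: Furan is lithiated selectively at C2 next to the ring oxygen, and SN2 alkylation of the 2-furyllithium by the primary dibromide, used in excess, should suppress double substitution.

**Step 9**
Reactants: 16 2-(4-bromobutyl)furan
Product: 17 2-(hex-5-yn-1-yl)furan
Conditions: LiC≡CH·H2NCH2CH2NH2 (1.5 equiv), DMSO, 10 °C → rt
Reagents that add atoms: lithium acetylide–ethylenediamine complex, [Li]C#C.NCCN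
Why: This is the same SN2 acetylide alkylation of a primary bromide as in step 5, on a substrate with no acidic or electrophilic site other than the C–Br bond.

**Step 10**
Reactants: 18 pent-4-yn-1-ol
Product: 19 5-bromopent-4-yn-1-ol
Conditions: NBS (1.1 equiv), AgNO3 (10 mol%), acetone, rt, dark
Reagents that add atoms: N-bromosuccinimide, O=C1CCC(=O)N1Br
Why: Silver-catalysed electrophilic bromination of a terminal alkyne proceeds through a silver acetylide that is brominated by NBS and tolerates the free hydroxyl group.

**Step 11**
Reactants: 17 2-(hex-5-yn-1-yl)furan; 19 5-bromopent-4-yn-1-ol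
Product: 20 11-(furan-2-yl)undeca-4,6-diyn-1-ol
Conditions: CuCl (5 mol%), NH2OH·HCl, n-BuNH2 (30% aq), MeOH, 0 °C → rt
Reagents that add atoms: none
Why: Cadiot–Chodkiewicz coupling of a terminal alkyne with a bromoalkynol is a standard route to unsymmetrical diynols, and the bromine is placed on the furan-free partner so that no electrophilic bromine source ever meets a furan.

**Step 12**
Reactants: 12 19-(furan-2-yl)nonadeca-5,7-diynoic acid; 20 11-(furan-2-yl)undeca-4,6-diyn-1-ol
Product: 21 11-(furan-2-yl)undeca-4,6-diyn-1-yl 19-(furan-2-yl)nonadeca-5,7-diynoate (target)
Conditions: DCC (1.1 equiv), DMAP (10 mol%), CH2Cl2, 0 °C → rt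
Reagents that add atoms: none
Why: Steglich esterification through the O-acylisourea and acylpyridinium should join a primary alcohol and an unhindered acid under neutral conditions that spare both furans and both diynes.

**Compound list**

1 | 12-bromododecan-1-ol | OCCCCCCCCCCCCBr | starting material
2 | 12-bromododecanal | O=CCCCCCCCCCCCBr | intermediate
3 | vinylmagnesium bromide | C=C[Mg]Br | starting material
4 | 14-bromotetradec-1-en-3-ol (racemic) | C=CC(O)CCCCCCCCCCCBr | intermediate
5 | methoxyallene (1-methoxypropa-1,2-diene) | COC=C=C | starting material
6 | 14-bromo-3-[(1-methoxyprop-2-en-1-yl)oxy]tetradec-1-ene (mixture of diastereomers) | C=CC(OC)OC(C=C)CCCCCCCCCCCBr | intermediate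
7 | 2-(11-bromoundecyl)-5-methoxy-2,5-dihydrofuran (mixture of diastereomers, not isolated) | COC1C=CC(CCCCCCCCCCCBr)O1 | intermediate
8 | 2-(11-bromoundecyl)furan | BrCCCCCCCCCCCc1ccco1 | intermediate
9 | 2-(tridec-12-yn-1-yl)furan | C#CCCCCCCCCCCCc1ccco1 | intermediate
10 | hex-5-ynoic acid | C#CCCCC(=O)O | starting material
11 | 6-bromohex-5-ynoic acid | OC(=O)CCCC#CBr | intermediate
12 | 19-(furan-2-yl)nonadeca-5,7-diynoic acid | OC(=O)CCCC#CC#CCCCCCCCCCCCc1ccco1 | intermediate
13 | furan | c1ccoc1 | starting material
14 | 1,4-dibromobutane | BrCCCCBr | starting material
15 | 2-furyllithium (not isolated) | [Li]c1ccco1 | intermediate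
16 | 2-(4-bromobutyl)furan | BrCCCCc1ccco1 | intermediate
17 | 2-(hex-5-yn-1-yl)furan | C#CCCCCc1ccco1 | intermediate
18 | pent-4-yn-1-ol | C#CCCCO | starting material
19 | 5-bromopent-4-yn-1-ol | OCCCC#CBr | intermediate
20 | 11-(furan-2-yl)undeca-4,6-diyn-1-ol | OCCCC#CC#CCCCCc1ccco1 | intermediate
21 | 11-(furan-2-yl)undeca-4,6-diyn-1-yl 19-(furan-2-yl)nonadeca-5,7-diynoate | O=C(CCCC#CC#CCCCCCCCCCCCc1ccco1)OCCCC#CC#CCCCCc1ccco1 | target

**Step count**

Total: 12 steps. Longest linear sequence: 7 steps (steps 1, 2, 3, 4, 5, 7 and 12).

**Steps most likely to fail**

Step 4. The ruthenium carbene may be held back by chelation to the acetal oxygens, the mixed acetal may hydrolyse before it closes, and the electron-rich furan may oligomerise under the acid used for aromatisation. The fallback keeps the C3=C4 ring closure but moves to the lactone oxidation level. Setting out from 4, the hydroxyl is acylated with acryloyl chloride (Et3N, CH2Cl2, 0 °C) to give 14-bromotetradec-1-en-3-yl prop-2-enoate F1. Ring-closing metathesis with (H2IMes)(PCy3)Cl2Ru=CHPh in toluene at 80 °C should then give 5-(11-bromoundecyl)furan-2(5H)-one F2. Reduction with i-Bu2AlH in CH2Cl2 at −78 °C should give 5-(11-bromoundecyl)-2,5-dihydrofuran-2-ol F3, which loses water on work-up with dilute acid and comes back to the route at 8.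

Step 3. Oligomerisation of the allene may outpace capture of the π-allyl complex by a secondary alcohol, the amine may slowly quaternise the primary bromide, and the mixed acetal may be lost by hydrolysis during purification. The fallback replaces the metal-catalysed addition by an acid-catalysed acetal exchange. Setting out from 4, treatment with an excess of 3,3-dimethoxyprop-1-ene and pyridinium p-toluenesulfonate in toluene at 40 °C under reduced pressure, so that methanol is removed, should give the mixed acetal and comes back to the route directly at 6; no compound outside the list arises (F0).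

Step 7. Homocoupling of the bromoalkyne may compete with heterocoupling, the lipophilic alkyne and the carboxylate salt may not share a phase in the aqueous amine medium, and the acidic work-up may erode the furan. The fallback reverses the order of the last two bond formations so that the diyne is made between two neutral partners. Setting out from 11 and 20, Steglich esterification (DCC, DMAP, CH2Cl2) should give 11-(furan-2-yl)undeca-4,6-diyn-1-yl 6-bromohex-5-ynoate F4. Cadiot–Chodkiewicz coupling of this bromoalkyne with 9 (CuCl, NH2OH·HCl, n-BuNH2, MeOH/THF, 0 °C) then comes back to the route at 21, and step 12 is no longer needed.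

**Further compounds**

F1 | step 4 | 14-bromotetradec-1-en-3-yl prop-2-enoate | C=CC(=O)OC(C=C)CCCCCCCCCCCBr
F2 | step 4 | 5-(11-bromoundecyl)furan-2(5H)-one | O=C1C=CC(CCCCCCCCCCCBr)O1
F3 | step 4 | 5-(11-bromoundecyl)-2,5-dihydrofuran-2-ol | OC1C=CC(CCCCCCCCCCCBr)O1
F0 | step 3 | none | none
F4 | step 7 | 11-(furan-2-yl)undeca-4,6-diyn-1-yl 6-bromohex-5-ynoate | O=C(CCCC#CBr)OCCCC#CC#CCCCCc1ccco1
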